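(Readings and results come from a simulation with made-up constants, noise included.)

E forms, by the candidate steps, from L and J, X from the same pair, and Q from two J without L.

the same everywhere: L 0.20 M

| charge | J | remark | time |
|---|---|---|---|
| maple | 0.79 equiv | run made earlier |  |
| cedar | 3.7 equiv | run made earlier |  |
| elm | 11 equiv | run made earlier |  |
| alpha | 1.00 equiv |  | 40 min |
| epsilon | 2.00 equiv |  | 40 min |
| eta | 4.00 equiv |  | 40 min |
| gamma | 8.00 equiv |  | 40 min |
| delta | 15.0 equiv |  | 40 min |

| run | time / min | E / % |
|---|---|---|
| maple | 4.00 | 18.7 |
| maple | 10.0 | 24.4 |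
| maple | 20.0 | 28.6 |
| maple | 30.0 | 28.5 |
| maple | 40.0 | 28.9 |
| cedar | 4.00 | 39.5 |
| cedar | 10.0 | 45.9 |
| cedar | 20.0 | 47.8 |
| cedar | 30.0 | 47.9 |
| cedar | 40.0 | 48.4 |
| elm | 4.00 | 47.3 |
| elm | 10.0 | 49.5 |
| elm | 20.0 | 50.3 |
| elm | 30.0 | 50.4 |
| elm | 40.0 | 49.6 |

(each reading ± 0.5 percentage points)

- the earlier runs were read with a standard deviation of 0.5 percentage points
- candidate steps: L + J -> E; L + J -> X; 2 J -> Q
- "hardly changes" means that all values lie within two and a half points (for a concentration: within two and a half percent of the largest)

* amount of E at the end, in percent of the L charged for alpha, epsilon, eta, gamma, delta, in this order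
* how the row runs (falls all the way / falls, then rises / rises, then falls / rises all the way / hardly changes)

Follow one L first: at the fork between E and X, the two steps take the same partners, so its odds should hold through a run. Elm, with 11 equiv of J, levels at 50.1 %, half of the L charged, and cedar, with 3.7 equiv, levels at 48.0 %. Elm's reading, with its L taken as fully turned, serves as the selectivity, and E divided by it gives the fraction of L turned.

Now follow one J: it meets L or another J. Maple levels at 28.7 %, so by this reading 57.3 % of its L was turned, taking 72.4 % of its J, and the remainder, if J is gone at the plateau, went to Q.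

How does this carry to other charges? If J's odds at its fork follow the ratio of L to J, and the pulls are about equal, the L left once J is gone falls about exponentially with j, the equivalents of J charged. Call the reach of J the fall in ln(L left) per equivalent charged, 1.07 as read from maple. Then E at the end is the selectivity times the fraction of L turned, one minus exp(−reach × j).

The readings level by 20.0 min, inside the 40 min asked. This reckoning gives 33.0 %, 44.3 %, 49.4 %, 50.1 % and 50.1 %, rising all the way. For cedar it gives 49.1 % against the 48.0 % read, so the upper points of this reckoning may stand high by about 1.1 percentage points.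

The forecast, with other figures but the same shape, reads 32.5 %, 44.5 %, 48.7 %, 50 % and 50.2 %, rises all the way, on the ground that “E stops forming because J runs out, not because of a slow step or an equilibrium”.

The flask gives 33.9 %, 44.9 %, 48.8 %, 49.7 % and 49.9 %: rises all the way.

    L + J → E (k = 0.640 M⁻¹ min⁻¹)
    L + J → X (k = 0.640 M⁻¹ min⁻¹)
    2 J → Q (k = 0.480 M⁻¹ min⁻¹)

In alpha, the step to Q had done half of its turnover up to 40 min by 1.34 min and the step to X by 2.45 min, and at 20.0 min J stood at 3.93 % of its charge. Alpha's L at 40.0 min, 32.3 %, gives a reach of 1.13 against the 1.07 from maple. Epsilon at 40.0 min, with L at 10.1 % and J at 2.29 % of its charge, gives 1.15. At 400 min, with J at 0 %, epsilon's L stands at 6.26 %, a reach of 1.39.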